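Locants: unprimed = 7-hydroxycoumarin half (benzenoid ring B, pyranone B); primed = 7-methoxycoumarin half (benzenoid ring A, pyranone A).

**Plan**
1. The retrosynthesis first removes the group on C7–O and the two enol methyl ethers. It then cuts pyranone A at C2'–C3' and O1'–C2' (an acetyl group plus a carbonate carbon), pyranone B at C3–C4 (an O-acetate closing on the C4 ester carbon), and the acetyl–C4a' bond on ring A.
2. This leaves a 3-aryl-4,6-dihydroxy-2-methylbenzoate. Its ring B carries acyl carbon C4 on C4a, methyl on C5, aryl on C6, and oxygen on C7 and C8a in a 1,3 relation, which is the pattern of an aromatised 2,4-dioxocyclohexane-1-carboxylate.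
3. Ring B is therefore cut at C4a–C5 and C7–C8 into ethyl acetoacetate and an ethyl 2-arylbut-2-enoate. The enoate goes back through its C=C bond (Wittig) and its aryl–CO bond (lithiation, oxalate) to 3,5-dimethoxytoluene.
4. In the forward direction ring A is bought, carbocycle B is annulated (step 3) and aromatised (step 4), and both pyranones close together (step 9).
5. The twofold symmetry of the 2,6-dimethoxy-4-methylphenyl group makes its acetylation unambiguous, and chelation selects the methoxy group that becomes O1'. A tosylate guards C7–O because it survives TiCl4 and BCl3 and deactivates ring B.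
6. The target has no stereocentre. The three sp3 centres made in step 3 vanish in step 4, and the biaryl axis, stereogenic from step 6 on, is formed as the racemate.

Key step: step 3

Assumption: the target SMILES carries no descriptor for the biaryl axis, so the racemate is taken as the goal.

**Step 1**
Reactants: 1 3,5-dimethoxytoluene; 2 diethyl oxalate
Product: 4 ethyl 2-(2,6-dimethoxy-4-methylphenyl)-2-oxoacetate, via aryllithium 3 (not isolated)
Conditions: n-BuLi, THF, 0 °C to rt; cannulate into 2 (3 equiv.), THF, −78 °C; 1 M HCl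
Reagents that add atoms: none
Why: Directed ortho-metalation occurs at the position flanked by both methoxy groups, and inverse addition of the aryllithium to excess oxalate is the standard acylation that stops at the aryl glyoxylate.

**Step 2**
Reactants: 4 ethyl 2-(2,6-dimethoxy-4-methylphenyl)-2-oxoacetate
Product: 5 ethyl (E)-2-(2,6-dimethoxy-4-methylphenyl)but-2-enoate
Conditions: EtPPh3Br, KOtBu, THF, 0 °C; add 4, −78 °C to rt
Reagents that add atoms: ethyltriphenylphosphonium bromide, CC[P+](c1ccccc1)(c1ccccc1)c1ccccc1.[Br-]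
Why: In this Wittig olefination the non-enolisable, strongly electrophilic keto carbonyl reacts ahead of the ester, the E ester (methyl cis to the twisted aryl group) is expected to prevail, and any Z isomer can be carried on because the alkene geometry is lost in step 3.

**Step 3**
Reactants: 5 ethyl (E)-2-(2,6-dimethoxy-4-methylphenyl)but-2-enoate; 6 ethyl acetoacetate
Product: 10 ethyl 3-(2,6-dimethoxy-4-methylphenyl)-2-methyl-4,6-dioxocyclohexane-1-carboxylate, via sodium enolate 7 (not isolated), via Michael adduct 8 (not isolated), via sodium dionate 9 (not isolated)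
Conditions: NaOEt (1.1 equiv.), EtOH (concentrated), reflux; then 2 M HCl, 0 °C
Reagents that add atoms: none
Why: Enolate 7 adds through its central carbon to the β-carbon of 5 (future C4a–C5 bond), proton transfer in adduct 8 exposes the enolate of the acetyl methyl group, and that carbon acylates the ester inherited from 5 with loss of ethoxide (future C7–C8 bond). The closest known reaction is the Michael–Claisen annulation of acetoacetates with crotonates that gives dihydroorsellinates; the acceptor here differs only by its α-aryl group. The one new ring closes in a favoured 6-(enolendo)-exo-trig acylation, and no other enolate–carbonyl pairing within 8 could give a ring of more than four members, so the placement of ester, methyl, aryl and both oxygens on ring B follows from connectivity alone. The three new sp3 centres (C1, C2, C3 of the cyclohexane) arise under equilibrating conditions, nothing needs to control them, and all three are erased in step 4. The selectivity required is kinetic, forward addition against retro-Michael cleavage and self-condensation of 6: the two ortho methoxy groups hold the aryl ring perpendicular to the enoate, so the acceptor stays electronically a crotonate with its steric load centred on Cα and not on the attacked Cβ. A full equivalent of NaOEt converts 10 as it forms into the sparingly soluble vinylogous carboxylate 9, and this irreversible deprotonation drains all preceding equilibria.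

**Step 4**
Reactants: 10 ethyl 3-(2,6-dimethoxy-4-methylphenyl)-2-methyl-4,6-dioxocyclohexane-1-carboxylate
Product: 11 ethyl 3-(2,6-dimethoxy-4-methylphenyl)-4,6-dihydroxy-2-methylbenzoate
Conditions: DDQ (2,3-dichloro-5,6-dicyano-1,4-benzoquinone, 1.1 equiv.), 1,4-dioxane, reflux
Reagents that add atoms: none
Why: In this quinone dehydrogenation DDQ takes hydride from C2 of the enolised β-keto ester to give a cyclohexenedione that is a keto tautomer of the resorcinol and enolises at once, the alcohol-free medium keeps the C4 oxygen from being etherified, and the ring A methyl group, meta to both methoxy groups, is not activated toward the quinone.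

**Step 5**
Reactants: 11 ethyl 3-(2,6-dimethoxy-4-methylphenyl)-4,6-dihydroxy-2-methylbenzoate
Product: 13 ethyl 6-acetoxy-3-(2,6-dimethoxy-4-methylphenyl)-2-methyl-4-(tosyloxy)benzoate, via monotosylate 12 (not isolated)
Conditions: TsCl (1.0 equiv.), Et3N, CH2Cl2, 0 °C; then Ac2O, 4-(dimethylamino)pyridine (cat.), rt
Reagents that add atoms: 4-toluenesulfonyl chloride, Cc1ccc(cc1)S(=O)(=O)Cl; acetic anhydride, CC(=O)OC(C)=O
Why: This is a chemoselective sulfonylation followed by catalysed acetylation, in which the 4-OH para to the ester is the more acidic and is not hydrogen-bonded to the ester carbonyl, so it takes the single equivalent of TsCl before the chelated 6-OH receives the acetyl group needed in step 9, and a sulfonate is preferred to a benzyl ether because it withstands the Lewis acids of steps 6 and 7 and deactivates ring B.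

**Step 6**
Reactants: 13 ethyl 6-acetoxy-3-(2,6-dimethoxy-4-methylphenyl)-2-methyl-4-(tosyloxy)benzoate
Product: 14 ethyl 6-acetoxy-3-(3-acetyl-2,6-dimethoxy-4-methylphenyl)-2-methyl-4-(tosyloxy)benzoate (racemic about the biaryl axis)
Conditions: AcCl, TiCl4, CH2Cl2, −10 to 0 °C
Reagents that add atoms: acetyl chloride, CC(=O)Cl
Why: In this Friedel–Crafts acylation the two equivalent free positions of ring A are each ortho and para to a methoxy group and ortho to the methyl group, as in the known acetylation of orcinol dimethyl ether, whereas the only free position of ring B lies between a sulfonate and an acetate on an ester-bearing ring, and the first acetyl group deactivates ring A against a second.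

**Step 7**
Reactants: 14 ethyl 6-acetoxy-3-(3-acetyl-2,6-dimethoxy-4-methylphenyl)-2-methyl-4-(tosyloxy)benzoate
Product: 16 ethyl 6-acetoxy-3-(3-acetyl-2-hydroxy-6-methoxy-4-methylphenyl)-2-methyl-4-(tosyloxy)benzoate (racemic), via boron chelate 15 (not isolated)
Conditions: BCl3 (1.2 equiv.), CH2Cl2, −78 to −10 °C; then H2O
Reagents that add atoms: none
Why: In this chelation-directed aryl methyl ether cleavage BCl3 binds the ketone oxygen and the adjacent methoxy oxygen in a six-membered chelate and chloride removes only that methyl group, while the methoxy group para to the acetyl group, the tosylate, the acetate and the hindered ester should persist at low temperature.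

**Step 8**
Reactants: 16 ethyl 6-acetoxy-3-(3-acetyl-2-hydroxy-6-methoxy-4-methylphenyl)-2-methyl-4-(tosyloxy)benzoate
Product: 17 ethyl 6-acetoxy-3-[3-acetyl-2-(ethoxycarbonyloxy)-6-methoxy-4-methylphenyl]-2-methyl-4-(tosyloxy)benzoate (racemic)
Conditions: ClCO2Et, Et3N, 4-(dimethylamino)pyridine (cat.), CH2Cl2, 0 °C to rt
Reagents that add atoms: ethyl chloroformate, CCOC(=O)Cl
Why: O-Acylation of the single free phenol with a chloroformate under nucleophilic catalysis places the future C2' carbon next to the acetyl group and avoids the hot alkoxide of the intermolecular diethyl carbonate method, which would endanger the tosylate.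

**Step 9**
Reactants: 17 ethyl 6-acetoxy-3-[3-acetyl-2-(ethoxycarbonyloxy)-6-methoxy-4-methylphenyl]-2-methyl-4-(tosyloxy)benzoate
Product: 19 4,4'-dihydroxy-7'-methoxy-5,5'-dimethyl-2,2'-dioxo-2H,2'H-[6,8'-bichromen]-7-yl 4-methylbenzenesulfonate (racemic), via keto ester 18 (not isolated)
Conditions: LiN(SiMe3)2 (5 equiv.), THF, −78 to 0 °C; then 2 M HCl, THF, 40 °C
Reagents that add atoms: none
Why: Two intramolecular Claisen-type acylations run side by side, the ring B acetate enolate closing on the neighbouring ethyl ester (Dieckmann-type closure known for O-acetyl salicylates and orsellinates) and the ring A ketone enolate taking the ethoxycarbonyl group from the neighbouring oxygen (Baker–Venkataraman-type O-to-C transfer) to give keto ester 18, which lactonises on acidification, while the silylamide is too weak a base to metalate the benzylic methyl groups and the cold medium spares the tosylate.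

**Step 10**
Reactants: 19 4,4'-dihydroxy-7'-methoxy-5,5'-dimethyl-2,2'-dioxo-2H,2'H-[6,8'-bichromen]-7-yl 4-methylbenzenesulfonate
Product: 20 4,4',7'-trimethoxy-5,5'-dimethyl-2,2'-dioxo-2H,2'H-[6,8'-bichromen]-7-yl 4-methylbenzenesulfonate (racemic)
Conditions: Me2SO4 (2.5 equiv.), K2CO3, acetone, reflux
Reagents that add atoms: dimethyl sulfate, COS(=O)(=O)OC
Why: O-Alkylation of the two vinylogous acids, the standard conversion of 4-hydroxycoumarins into 4-methoxycoumarins, meets no other acidic site because C7–O is still sulfonylated.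

**Step 11**
Reactants: 20 4,4',7'-trimethoxy-5,5'-dimethyl-2,2'-dioxo-2H,2'H-[6,8'-bichromen]-7-yl 4-methylbenzenesulfonate
Product: 22 7-hydroxy-4,4',7'-trimethoxy-5,5'-dimethyl-2H,2'H-[6,8'-bichromene]-2,2'-dione (racemic), via potassium phenoxide 21 (not isolated)
Conditions: K2CO3, MeOH–THF, 50 °C; then 1 M HCl
Reagents that add atoms: none
Why: In this base-mediated solvolysis of an aryl sulfonate methoxide attacks sulfur and expels the well-stabilised 7-oxidocoumarin, and methanol is the chosen medium because addition–elimination at C4 or C4' only exchanges methoxy for methoxy and any lactone opening is reversed on acidification.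

**Compound list**
1 | 3,5-dimethoxytoluene | Cc1cc(OC)cc(OC)c1 | starting material
2 | diethyl oxalate | CCOC(=O)C(=O)OCC | starting material
3 | (2,6-dimethoxy-4-methylphenyl)lithium | [Li]c1c(OC)cc(C)cc1OC | intermediate
4 | ethyl 2-(2,6-dimethoxy-4-methylphenyl)-2-oxoacetate | CCOC(=O)C(=O)c1c(OC)cc(C)cc1OC | intermediate
5 | ethyl (E)-2-(2,6-dimethoxy-4-methylphenyl)but-2-enoate | CCOC(=O)/C(=C/C)c1c(OC)cc(C)cc1OC | intermediate
6 | ethyl acetoacetate | CCOC(=O)CC(C)=O | starting material
7 | sodium enolate of ethyl acetoacetate | CCOC(=O)C=C(C)[O-].[Na+] | intermediate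
8 | diethyl 2-acetyl-4-(2,6-dimethoxy-4-methylphenyl)-3-methylpentanedioate (diastereomer mixture) | CCOC(=O)C(C(C)=O)C(C)C(C(=O)OCC)c1c(OC)cc(C)cc1OC | intermediate
9 | sodium salt of 10 (vinylogous carboxylate) | CCOC(=O)C1C(C)C(c2c(OC)cc(C)cc2OC)C(=O)C=C1[O-].[Na+] | intermediate
10 | ethyl 3-(2,6-dimethoxy-4-methylphenyl)-2-methyl-4,6-dioxocyclohexane-1-carboxylate (three transient centres, configuration immaterial) | CCOC(=O)C1C(C)C(c2c(OC)cc(C)cc2OC)C(=O)CC1=O | intermediate
11 | ethyl 3-(2,6-dimethoxy-4-methylphenyl)-4,6-dihydroxy-2-methylbenzoate | CCOC(=O)c1c(C)c(-c2c(OC)cc(C)cc2OC)c(O)cc1O | intermediate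
12 | ethyl 3-(2,6-dimethoxy-4-methylphenyl)-6-hydroxy-2-methyl-4-(tosyloxy)benzoate | CCOC(=O)c1c(C)c(-c2c(OC)cc(C)cc2OC)c(OS(=O)(=O)c2ccc(C)cc2)cc1O | intermediate
13 | ethyl 6-acetoxy-3-(2,6-dimethoxy-4-methylphenyl)-2-methyl-4-(tosyloxy)benzoate | CCOC(=O)c1c(C)c(-c2c(OC)cc(C)cc2OC)c(OS(=O)(=O)c2ccc(C)cc2)cc1OC(C)=O | intermediate
14 | ethyl 6-acetoxy-3-(3-acetyl-2,6-dimethoxy-4-methylphenyl)-2-methyl-4-(tosyloxy)benzoate (racemic axis) | CCOC(=O)c1c(C)c(-c2c(OC)cc(C)c(C(C)=O)c2OC)c(OS(=O)(=O)c2ccc(C)cc2)cc1OC(C)=O | intermediate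
15 | dichloroboron aryloxide chelate of 16 | CCOC(=O)c1c(C)c(-c2c(OC)cc(C)c(C(C)=O)c2OB(Cl)Cl)c(OS(=O)(=O)c2ccc(C)cc2)cc1OC(C)=O | intermediate
16 | ethyl 6-acetoxy-3-(3-acetyl-2-hydroxy-6-methoxy-4-methylphenyl)-2-methyl-4-(tosyloxy)benzoate (racemic axis) | CCOC(=O)c1c(C)c(-c2c(OC)cc(C)c(C(C)=O)c2O)c(OS(=O)(=O)c2ccc(C)cc2)cc1OC(C)=O | intermediate
17 | ethyl 6-acetoxy-3-[3-acetyl-2-(ethoxycarbonyloxy)-6-methoxy-4-methylphenyl]-2-methyl-4-(tosyloxy)benzoate (racemic axis) | CCOC(=O)c1c(C)c(-c2c(OC)cc(C)c(C(C)=O)c2OC(=O)OCC)c(OS(=O)(=O)c2ccc(C)cc2)cc1OC(C)=O | intermediate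
18 | ethyl 3-[2-hydroxy-3-(4-hydroxy-5-methyl-2-oxo-7-tosyloxy-2H-chromen-6-yl)-4-methoxy-6-methylphenyl]-3-oxopropanoate (racemic axis) | CCOC(=O)CC(=O)c1c(C)cc(OC)c(-c2c(OS(=O)(=O)c3ccc(C)cc3)cc3oc(=O)cc(O)c3c2C)c1O | intermediate
19 | 4,4'-dihydroxy-7'-methoxy-5,5'-dimethyl-2,2'-dioxo-2H,2'H-[6,8'-bichromen]-7-yl 4-methylbenzenesulfonate (racemic axis) | COc1cc(C)c2c(O)cc(=O)oc2c1-c1c(OS(=O)(=O)c3ccc(C)cc3)cc2oc(=O)cc(O)c2c1C | intermediate
20 | 4,4',7'-trimethoxy-5,5'-dimethyl-2,2'-dioxo-2H,2'H-[6,8'-bichromen]-7-yl 4-methylbenzenesulfonate (racemic axis) | COc1cc(C)c2c(OC)cc(=O)oc2c1-c1c(OS(=O)(=O)c3ccc(C)cc3)cc2oc(=O)cc(OC)c2c1C | intermediate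
21 | potassium 7-phenoxide of 22 | COc1cc(C)c2c(OC)cc(=O)oc2c1-c1c([O-])cc2oc(=O)cc(OC)c2c1C.[K+] | intermediate
22 | 7-hydroxy-4,4',7'-trimethoxy-5,5'-dimethyl-2H,2'H-[6,8'-bichromene]-2,2'-dione (racemic axis) | COc1cc(C)c2c(OC)cc(=O)oc2c1-c1c(O)cc2oc(=O)cc(OC)c2c1C | target

Total step count: 11. Longest linear sequence: 11 steps (1 to 22).

**Steps most likely to fail**

**Step 3.**
- Risk: the conjugate addition may be too slow at a β-carbon next to the bulky α-aryl group. Retro-addition and self-condensation of 6 could then use up the material before the ring-closing acylation pulls the equilibria forward.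
- Fallback (sets out from 4 and 6, returns at 8): the polarity of the Michael step is inverted, so the same adduct arises through the C5–C6 bond.
- Reduction of 4 (NaBH4, EtOH, 0 °C) should give ethyl 2-(2,6-dimethoxy-4-methylphenyl)-2-hydroxyacetate F1. Ionic hydrogenation of this electron-rich benzylic alcohol (Et3SiH, CF3CO2H, CH2Cl2) should give ethyl 2-(2,6-dimethoxy-4-methylphenyl)acetate F2.
- Knoevenagel condensation of 6 with acetaldehyde (piperidine cat., 0 °C) gives ethyl 2-acetylbut-2-enoate F3.
- The lithium enolate of F2 (LiN(iPr)2, THF, −78 °C) should add irreversibly to the doubly activated acceptor F3, because an ester enolate is exchanged for a β-keto ester enolate. Protonation gives 8, and NaOEt in EtOH closes it to 10 by the same Claisen condensation.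

**Step 9.**
- Risk: acyl scrambling between the two different enolates, or fragmentation of the aryl acetate enolate with loss of ketene, could outrun one of the two ring closures.
- Fallback (sets out from 13, returns at 20): the pyranones are closed one at a time, and pyranone B is made before ring A carries any enolisable group.
- LiN(SiMe3)2 (THF, −78 to 0 °C) converts 13 into 6-(2,6-dimethoxy-4-methylphenyl)-4-hydroxy-5-methyl-2-oxo-2H-chromen-7-yl 4-methylbenzenesulfonate F4.
- Me2SO4 and K2CO3 in acetone give the 4-methoxy compound 6-(2,6-dimethoxy-4-methylphenyl)-4-methoxy-5-methyl-2-oxo-2H-chromen-7-yl 4-methylbenzenesulfonate F5.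
- AcCl and TiCl4 acetylate ring A to 6-(3-acetyl-2,6-dimethoxy-4-methylphenyl)-4-methoxy-5-methyl-2-oxo-2H-chromen-7-yl 4-methylbenzenesulfonate F6.
- BCl3 frees the chelated phenol 6-(3-acetyl-2-hydroxy-6-methoxy-4-methylphenyl)-4-methoxy-5-methyl-2-oxo-2H-chromen-7-yl 4-methylbenzenesulfonate F7.
- ClCO2Et gives the carbonate 6-[3-acetyl-2-(ethoxycarbonyloxy)-6-methoxy-4-methylphenyl]-4-methoxy-5-methyl-2-oxo-2H-chromen-7-yl 4-methylbenzenesulfonate F8.
- LiN(SiMe3)2 followed by aqueous HCl closes pyranone A to 4'-hydroxy-4,7'-dimethoxy-5,5'-dimethyl-2,2'-dioxo-2H,2'H-[6,8'-bichromen]-7-yl 4-methylbenzenesulfonate F9.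
- A last methylation (Me2SO4, K2CO3) gives 20 and would also restore any C4 methoxy group lost to BCl3.

**Step 4.**
- Risk: hydride transfer from the strongly enolised, electron-poor vinylogous acid may stall, or the enol may add to the quinone instead of being dehydrogenated.
- Fallback (sets out from 10, returns at 11): halogenative aromatisation with a reductive clean-up, the classical treatment of dihydroorsellinates.
- Excess Br2 (4 equiv., AcOH, rt) should aromatise ring B by bromination and loss of HBr, and should deliberately fill every free aromatic position. The product is ethyl 5-bromo-3-(3,5-dibromo-2,6-dimethoxy-4-methylphenyl)-4,6-dihydroxy-2-methylbenzoate F10.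
- Hydrogenolysis of all three C–Br bonds (H2, Pd/C, NaOAc, EtOH) then gives 11. Competing bromination of ring A therefore does no lasting harm.

**Further compounds**
F1 | step 3 | ethyl 2-(2,6-dimethoxy-4-methylphenyl)-2-hydroxyacetate (racemic) | CCOC(=O)C(O)c1c(OC)cc(C)cc1OC
F2 | step 3 | ethyl 2-(2,6-dimethoxy-4-methylphenyl)acetate | CCOC(=O)Cc1c(OC)cc(C)cc1OC
F3 | step 3 | ethyl 2-acetylbut-2-enoate (E/Z mixture) | CCOC(=O)C(=CC)C(C)=O
F4 | step 9 | 6-(2,6-dimethoxy-4-methylphenyl)-4-hydroxy-5-methyl-2-oxo-2H-chromen-7-yl 4-methylbenzenesulfonate | COc1cc(C)cc(OC)c1-c1c(OS(=O)(=O)c2ccc(C)cc2)cc2oc(=O)cc(O)c2c1C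
F5 | step 9 | 6-(2,6-dimethoxy-4-methylphenyl)-4-methoxy-5-methyl-2-oxo-2H-chromen-7-yl 4-methylbenzenesulfonate | COc1cc(C)cc(OC)c1-c1c(OS(=O)(=O)c2ccc(C)cc2)cc2oc(=O)cc(OC)c2c1C
F6 | step 9 | 6-(3-acetyl-2,6-dimethoxy-4-methylphenyl)-4-methoxy-5-methyl-2-oxo-2H-chromen-7-yl 4-methylbenzenesulfonate (racemic axis) | COc1cc(C)c(C(C)=O)c(OC)c1-c1c(OS(=O)(=O)c2ccc(C)cc2)cc2oc(=O)cc(OC)c2c1C
F7 | step 9 | 6-(3-acetyl-2-hydroxy-6-methoxy-4-methylphenyl)-4-methoxy-5-methyl-2-oxo-2H-chromen-7-yl 4-methylbenzenesulfonate (racemic axis) | COc1cc(C)c(C(C)=O)c(O)c1-c1c(OS(=O)(=O)c2ccc(C)cc2)cc2oc(=O)cc(OC)c2c1C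
F8 | step 9 | 6-[3-acetyl-2-(ethoxycarbonyloxy)-6-methoxy-4-methylphenyl]-4-methoxy-5-methyl-2-oxo-2H-chromen-7-yl 4-methylbenzenesulfonate (racemic axis) | CCOC(=O)Oc1c(C(C)=O)c(C)cc(OC)c1-c1c(OS(=O)(=O)c2ccc(C)cc2)cc2oc(=O)cc(OC)c2c1C
F9 | step 9 | 4'-hydroxy-4,7'-dimethoxy-5,5'-dimethyl-2,2'-dioxo-2H,2'H-[6,8'-bichromen]-7-yl 4-methylbenzenesulfonate (racemic axis) | COc1cc(C)c2c(O)cc(=O)oc2c1-c1c(OS(=O)(=O)c3ccc(C)cc3)cc2oc(=O)cc(OC)c2c1C
F10 | step 4 | ethyl 5-bromo-3-(3,5-dibromo-2,6-dimethoxy-4-methylphenyl)-4,6-dihydroxy-2-methylbenzoate | CCOC(=O)c1c(C)c(-c2c(OC)c(Br)c(C)c(Br)c2OC)c(O)c(Br)c1O
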